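The leftover substrate at the end of a cold addition is where I start, since you want a quick number and your hunch is that north-east wins.

| flask | substrate | reagent | temperature | remark | time |
|---|---|---|---|---|---|
| cedar | 0.10 M | 0.90 equiv | 10 °C | run made earlier |  |
| ash | 0.067 M | 0.90 equiv | 25 °C | run made earlier |  |
| alder | 0.15 M | 0.90 equiv | 10 °C | run made earlier |  |
| east | 0.10 M | 0.900 equiv (fed, over 80 min) | 25 °C | all else is in the flask from the start; the feed brings no volume worth counting | 2.0 h |
| south | 0.10 M (in portions, 4, over 80 min) | 0.900 equiv | 25 °C | first portion at the start, last at 80 min | 2.0 h |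
| south-west | 0.10 M | 0.900 equiv | 25 °C | everything together at the start | 2.0 h |
| north-east | 0.10 M (fed, over 80 min) | 0.900 equiv |  | the addition at −15 °C, then warmed to 25 °C; the feed brings no volume worth counting | 2.0 h |

| cedar: time / h | cedar: mono adduct / % | ash: time / min | ash: mono adduct / % | alder: time / h | alder: mono adduct / % |
|---|---|---|---|---|---|
| 0.200 | 11.0 | 20.0 | 21.5 | 0.250 | 16.6 |
| 0.333 | 15.4 | 40.0 | 25.6 | 0.833 | 26.7 |
| 0.667 | 22.0 | 60.0 | 25.6 | 1.33 | 27.6 |
| 1.33 | 27.5 | 80.0 | 24.8 | 2.00 | 27.5 |
| 3.00 | 27.3 | 90.0 | 24.7 | 3.00 | 26.5 |

(each reading ± 0.3 percentage points)

- which flask leads in amount of mono adduct, in percent of the substrate charged ("all alike" within 1.5 percentage points) (east / south / south-west / north-east / all alike)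
- how much mono adduct is there at the end, in percent of the substrate charged: east
- how much mono adduct is there at the end, in percent of the substrate charged: south
- how much mono adduct is there at the end, in percent of the substrate charged: south-west
- how much mono adduct is there at the end, in percent of the substrate charged: north-east



With equivalents held, the readings run on concentration times time: alder's 16.6% at 0.250 h counts as 0.375 h for cedar, just past cedar's 15.4% at 0.333 h. So I work with one quantity. North-east's warm stage of 40.0 min at 0.10 M reads 59.7 min on what I call the ash clock, a flask's time multiplied by its substrate concentration and divided by ash's.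

Temperature goes in logarithms. Cedar reads 22.0% at 59.7 min on that clock, and ash reads 21.5% at 20.0 min, so going from 25 °C to 10 °C costs 0.475 in powers of ten. North-east's feed at −15 °C lies below both of these temperatures, so I take that cost as the least it pays. The cold feed, with half the substrate in on average, then adds at most 20.0 min, a third of what the warm stage reads.

So north-east ends at most at 79.7 min on the ash clock, and my number for it is ash's 25.6% at 60.0 min, with ash's 24.8% at 80.0 min as the low edge. South-west sits at 179 min, past ash's last reading of 24.7%, so I put it lower. For east and south the charge ratio shifts during addition, so this clock gives me no number.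

The forecast says east 25%, south 18.5%, south-west 24%, north-east 25.3%, with north-east leading, and holds that “Reagent feed does not change selectivity”.

The simulation gives east 11.9%, south 20.8%, south-west 22.0% and north-east 25.8%, so north-east leads.

    substrate + reagent → mono adduct + released group (k = 0.00670 /M/s, Ea = 54.0 kJ/mol)
    reagent + mono adduct → bis adduct + released group (k = 0.00730 /M/s, Ea = 58.0 kJ/mol)
    reagent + bis adduct → tris adduct + released group (k = 0.00980 /M/s, Ea = 69.0 kJ/mol)
    substrate + released group → side product (k = 2.80 × 10⁻⁴ /M/s, Ea = 76.0 kJ/mol)
    2 substrate → self-condensation product (k = 0.00280 /M/s, Ea = 67.0 kJ/mol)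
    (constants at 25 °C)

East ends with 60.5% of its substrate as self-condensation product, two substrate counted in each. North-east still holds 94.1% of its substrate at 1.33 h. Read at 8.0 h, the same flask stands at 597 min on the ash clock, ten times its 59.7 min, one power of ten further on. That neighbour holds 21.6% mono adduct, with 3.67% of the substrate left and the reagent, the limiting reagent there, down to 0.0136% of its charge.

(The numbers in the tables stem from a simulated flask on assumed constants; scatter was added.)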